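**Plan**

- Cuts: first the two acyl C–O bonds on O8 and O9; then C9–C10 of the ten-membered carbocycle (ring A, C1–C10). The C9 carbinol is bonded to C10, the α-carbon of the C1=C10–C14O2Me acrylate, a Baylis–Hillman-type array that is the retron of an α-metalated acrylate adding to a C9 aldehyde. Then C6–C7 together with the C12–O6 bond of the α-methylene-γ-butyrolactone (ring B, O–C6–C7–C11–C12), and last the C1=C10 alkene.
- Forward: neryl acetate is cut down to the C1–C6 chain, given the Z iodoenoate by an iodo-Wittig reaction and oxidised to the Z enal. A chromium allylation with the bromide made from (R)-glyceraldehyde acetonide and methyl acrylate joins the halves and closes ring B. The C8/C9 diol is unmasked, silylated and oxidised at C9, and ring A is closed last through C9–C10. Acetylation, desilylation, esterification and ketal hydrolysis finish the synthesis.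
- Stereochemistry: C8 comes from (R)-glyceraldehyde acetonide; C6 and C7 are set from C8 in the chromium allylation; C9 is set in the ring closure; the side-chain centre comes from (R)-3-bromo-2-hydroxy-2-methylpropanoic acid; the Z C4=C5 alkene comes from neryl acetate and the ring-cis C1=C10 alkene from the Z iodoenoate.

Key step: step 12

Remark: germacrane numbering is used (C13 exocyclic methylene, C14 ester carbon, C15 methyl), and the target is taken as the 6R,7S,8S,9S enantiomer with an (S)-configured side chain, as the SMILES encodes; where the C7 descriptor reads R (compounds with a free C8 hydroxyl) only the CIP priorities have changed.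

**Step 1**
Reactants: 1 neryl acetate
Product: 2 6,7-epoxyneryl acetate (racemic at the epoxide)
Conditions: mCPBA, CH2Cl2, 0 °C
Reagents that add atoms: mCPBA, O=C(OO)c1cccc(Cl)c1
Why: Prilezhaev epoxidation should take the electron-richer terminal trisubstituted alkene and leave the alkene deactivated by the allylic acetoxy group, and the epoxide carbon is excised later so its configuration does not matter.

**Step 2**
Reactants: 2 6,7-epoxyneryl acetate
Product: 4 (2Z)-3-methyl-6-oxohex-2-en-1-yl acetate, via vicinal diol 3 (not isolated)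
Conditions: H5IO6, THF/H2O, 0 °C
Reagents that add atoms: none
Why: Acid-promoted opening of the epoxide at its tertiary carbon and periodate glycol cleavage in the same flask should release acetone and the C1 aldehyde while the allylic acetate and the Z alkene stay intact.

**Step 3**
Reactants: 4 (2Z)-3-methyl-6-oxohex-2-en-1-yl acetate; 5 methyl (triphenylphosphoranylidene)acetate
Product: 7 methyl (2Z,6Z)-8-acetoxy-2-iodo-6-methylocta-2,6-dienoate, via iodo ylide 6 (not isolated)
Conditions: 5, NIS, CH2Cl2, −20 °C; then 4, −20 °C → rt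
Reagents that add atoms: N-iodosuccinimide, O=C1CCC(=O)N1I
Why: Iodination of the stabilised ylide gives the iodo ylide, whose Wittig reaction with the unhindered aldehyde should place the ester trans to the chain under the kinetic control typical of stabilised ylides and so give the Z iodoenoate (iodine cis to C2).

**Step 4**
Reactants: 7 methyl (2Z,6Z)-8-acetoxy-2-iodo-6-methylocta-2,6-dienoate
Product: 8 methyl (2Z,6Z)-8-hydroxy-2-iodo-6-methylocta-2,6-dienoate
Conditions: K2CO3 (cat.), MeOH, 0 °C
Reagents that add atoms: none
Why: Carbonate-catalysed transesterification (Zemplén-type methanolysis) should remove the acetate, the methyl ester being degenerate toward methanol and the vinylic iodide inert.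

**Step 5**
Reactants: 8 methyl (2Z,6Z)-8-hydroxy-2-iodo-6-methylocta-2,6-dienoate
Product: 9 methyl (2Z,6Z)-2-iodo-6-methyl-8-oxoocta-2,6-dienoate
Conditions: MnO2, CH2Cl2, rt
Reagents that add atoms: none
Why: MnO2 oxidises allylic alcohols selectively under neutral heterogeneous conditions, so the Z enal should form without isomerisation and without touching the iodoenoate.

**Step 6**
Reactants: 10 (R)-2,2-dimethyl-1,3-dioxolane-4-carbaldehyde; 11 methyl acrylate
Product: 12 methyl 2-{[(4R)-2,2-dimethyl-1,3-dioxolan-4-yl](hydroxy)methyl}prop-2-enoate (both carbinol epimers)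
Conditions: DABCO, dioxane/H2O (1:1), rt
Reagents that add atoms: none
Why: The Morita–Baylis–Hillman reaction forms the C7–C11 bond, the new carbinol centre being formed as an epimer mixture that is inconsequential because it becomes sp2 in the next step, while the dioxolane centre (later C8) is untouched.

**Step 7**
Reactants: 12 Baylis–Hillman adduct
Product: 13 methyl (2Z)-2-(bromomethyl)-3-[(4S)-2,2-dimethyl-1,3-dioxolan-4-yl]prop-2-enoate
Conditions: NBS, Me2S, CH2Cl2, 0 °C → rt
Reagents that add atoms: N-bromosuccinimide, O=C1CCC(=O)N1Br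
Why: The bromosulfonium reagent activates the hydroxyl and bromide attacks in the SN2' sense (Corey–Kim-type bromination with allylic transposition), which should give the thermodynamically preferred Z 2-(bromomethyl)enoate under non-acidic conditions that spare the acetonide.

**Step 8**
Reactants: 13 allylic bromide; 9 Z enal
Product: 16 trans-lactone acetonide (6R,7S,8S), via allylchromium dichloride 14 (not isolated), via seco hydroxy ester 15 (not isolated)
Conditions: CrCl2 (nickel-free, 2.5 equiv), THF, 0 °C → rt
Reagents that add atoms: none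
Why: In this Nozaki–Hiyama (chromium Barbier) 2-(alkoxycarbonyl)allylation, nickel-free divalent chromium should reduce the allylic bromide far faster than the alkenyl iodide, the equilibrating allylchromium adds 1,2 to the enal through a chair transition state with both substituents equatorial (anti adduct, hence the trans lactone once the chromium alkoxide lactonises in the flask), and attack on the allyl face that has the C8–O bond antiperiplanar to the forming C6–C7 bond with H8 toward the aldehyde (Felkin–Anh sense) should set 6R and 7S from the 8S centre.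

**Step 9**
Reactants: 16 trans-lactone acetonide
Product: 17 trans-lactone 8,9-diol (6R,7R,8S)
Conditions: AcOH/H2O (4:1), 40 °C
Reagents that add atoms: none
Why: Acid-catalysed hydrolysis of the terminal isopropylidene ketal should free the diol under conditions too mild to open the lactone, ionise the allylic C6–O bond or affect the iodoenoate.

**Step 10**
Reactants: 17 trans-lactone 8,9-diol
Product: 18 8,9-bis(triethylsilyl) ether (6R,7S,8S)
Conditions: TESOTf, 2,6-lutidine, CH2Cl2, −78 → 0 °C
Reagents that add atoms: triethylsilyl triflate, CC[Si](CC)(CC)OS(=O)(=O)C(F)(F)F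
Why: A silyl triflate with a hindered pyridine base silylates the primary and the hindered secondary hydroxyl rapidly at low temperature without a base strong enough to open or isomerise the lactone.

**Step 11**
Reactants: 18 8,9-bis(triethylsilyl) ether
Product: 19 C9 aldehyde with C8 triethylsilyloxy group and Z iodoenoate chain (6R,7S,8S)
Conditions: (COCl)2, DMSO, CH2Cl2, −78 → −40 °C; Et3N, −78 → 0 °C
Reagents that add atoms: none
Why: Under Swern conditions a primary triethylsilyl ether is cleaved by the chlorosulfonium species and oxidised directly to the aldehyde while the secondary silyl ether survives, which should give the α-silyloxy aldehyde without epimerisation at C8 at low temperature.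

**Step 12**
Reactants: 19 C9 aldehyde with C8 triethylsilyloxy group and Z iodoenoate chain
Product: 21 methyl (1(10)E,4Z,6R,7S,8S,9S)-9-hydroxy-8-(triethylsilyloxy)germacra-1(10),4,11(13)-trien-12,6-olid-14-oate, via alkenylchromium dichloride 20 (not isolated)
Conditions: CrCl2 (10 equiv), NiCl2 (cat.), degassed DMSO, rt, slow addition of 19 to high dilution (about 0.003 M)
Reagents that add atoms: none
Why: Divalent chromium reduces NiCl2 to zerovalent nickel, which inserts into the C10–I bond with retention; transmetalation gives the alkenylchromium 20 of trivalent chromium, an α-metalated acrylate that adds 1,2 to the C9 aldehyde (Nozaki–Hiyama–Kishi reaction, the closest known class being ring-forming additions of iodoalkenes, iodoenoates included, to aldehydes in medium rings). Ring A (ten-membered, C1–C10) closes in the 10-exo-trig mode by attack of sp2 C10 on the C9 carbonyl carbon, the carbonyl oxygen staying outside the ring. The new C9 stereocentre should be controlled by the C8 silyloxy centre and the closing ring: with the C9=O dipole antiperiplanar to the C8–O bond and the gauche C7–C8–C9–C10 torsion imposed by the tether, C10 reaches the face that puts O9 trans to O8 on the ring (9S). The step needs chemoselectivity for the aldehyde over the lactone, the two acrylate units and the silyl ether, which the low basicity of alkenylchromium reagents secures, and retention of the Z iodoenoate geometry so that C1=C10 is cis within the ring, which the configurationally stable C–Cr bond secures. Ring closure should outrun oligomerisation because of high dilution and because the trans-lactone and the cis C4=C5 alkene already bend the chain so that C10 lies near C9.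

**Step 13**
Reactants: 21 ring-closed C9 alcohol
Product: 22 methyl (1(10)E,4Z,6R,7S,8S,9S)-9-acetoxy-8-(triethylsilyloxy)germacra-1(10),4,11(13)-trien-12,6-olid-14-oate
Conditions: Ac2O, DMAP (cat.), pyridine, CH2Cl2, 0 °C → rt
Reagents that add atoms: acetic anhydride, CC(=O)OC(C)=O
Why: DMAP-catalysed acetylation of the secondary C9 hydroxyl does not break the C9–O bond and should therefore proceed with retention.

**Step 14**
Reactants: 22 C9 acetate with C8 silyl ether
Product: 23 methyl (1(10)E,4Z,6R,7R,8S,9S)-9-acetoxy-8-hydroxygermacra-1(10),4,11(13)-trien-12,6-olid-14-oate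
Conditions: HF·pyridine, pyridine, THF, 0 °C
Reagents that add atoms: none
Why: Fluoride-mediated desilylation under buffered, weakly acidic conditions should free the C8 hydroxyl without the acetyl migration from O9 that basic fluoride sources promote.

**Step 15**
Reactants: 24 (R)-3-bromo-2-hydroxy-2-methylpropanoic acid
Product: 26 (S)-2,3-dihydroxy-2-methylpropanoic acid, via (S)-2-methylglycidate 25 (not isolated)
Conditions: NaOH, H2O, 80 °C; then HCl to pH 2
Reagents that add atoms: sodium hydroxide, [Na+].[OH-]
Why: Intramolecular Williamson displacement of bromide gives the glycidate, which hydroxide opens at the unsubstituted CH2 carbon, so none of the four bonds of the tertiary centre is broken and the configuration is retained (the descriptor changes from R to S only through the priority change).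

**Step 16**
Reactants: 26 (S)-2,3-dihydroxy-2-methylpropanoic acid
Product: 28 methyl (S)-2,2,4-trimethyl-1,3-dioxolane-4-carboxylate, via methyl ester diol 27 (not isolated)
Conditions: MeOH, TsOH (cat.), reflux; then 2,2-dimethoxypropane, rt
Reagents that add atoms: methanol, CO; 2,2-dimethoxypropane, COC(C)(C)OC
Why: Fischer esterification followed by acid-catalysed transketalisation should give the five-membered ketal of the 1,2-diol, the ester blocking the competing dioxolanone formation.

**Step 17**
Reactants: 28 methyl (S)-2,2,4-trimethyl-1,3-dioxolane-4-carboxylate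
Product: 29 (S)-2,2,4-trimethyl-1,3-dioxolane-4-carboxylic acid
Conditions: LiOH, THF/H2O, 0 °C → rt; then cold 1 M HCl to pH 3
Reagents that add atoms: lithium hydroxide, [Li+].[OH-]
Why: Saponification by hydroxide followed by careful cold acidification should give the acid without loss of the acid-labile ketal, and the quaternary centre cannot epimerise.

**Step 18**
Reactants: 23 C8 alcohol; 29 (S)-2,2,4-trimethyl-1,3-dioxolane-4-carboxylic acid
Product: 31 acetonide-protected target (6R,7S,8S,9S; side chain 4S), via mixed anhydride 30 (not isolated)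
Conditions: 29, 2,4,6-trichlorobenzoyl chloride, Et3N, toluene, rt; then 23, DMAP, rt → 40 °C
Reagents that add atoms: none
Why: In this Yamaguchi esterification DMAP attacks the mixed anhydride at the less hindered aliphatic carbonyl and the acylpyridinium acylates the hindered C8 hydroxyl without breaking the C8–O bond, so C8 is retained.

**Step 19**
Reactants: 31 acetonide-protected target
Product: 32 CNP0197537.1
Conditions: AcOH/H2O (4:1), 45 °C
Reagents that add atoms: none
Why: Acid-catalysed hydrolysis of the side-chain isopropylidene ketal should release the tertiary and primary hydroxyls under conditions that leave the acetate, the ester linkages and the allylic lactone intact.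

**Compound list**

1 | neryl acetate, (2Z)-3,7-dimethylocta-2,6-dien-1-yl acetate | CC(C)=CCC/C(C)=C\COC(C)=O | starting material
2 | 6,7-epoxyneryl acetate, (2Z)-5-(3,3-dimethyloxiran-2-yl)-3-methylpent-2-en-1-yl acetate (racemic) | CC1(C)OC1CC/C(C)=C\COC(C)=O | intermediate
3 | (2Z)-6,7-dihydroxy-3,7-dimethyloct-2-en-1-yl acetate (racemic) | CC(C)(O)C(O)CC/C(C)=C\COC(C)=O | intermediate
4 | (2Z)-3-methyl-6-oxohex-2-en-1-yl acetate | O=CCC/C(C)=C\COC(C)=O | intermediate
5 | methyl (triphenylphosphoranylidene)acetate | COC(=O)C=P(c1ccccc1)(c1ccccc1)c1ccccc1 | starting material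
6 | methyl iodo(triphenylphosphoranylidene)acetate | COC(=O)C(I)=P(c1ccccc1)(c1ccccc1)c1ccccc1 | intermediate
7 | methyl (2Z,6Z)-8-acetoxy-2-iodo-6-methylocta-2,6-dienoate | COC(=O)/C(I)=C/CC/C(C)=C\COC(C)=O | intermediate
8 | methyl (2Z,6Z)-8-hydroxy-2-iodo-6-methylocta-2,6-dienoate | COC(=O)/C(I)=C/CC/C(C)=C\CO | intermediate
9 | methyl (2Z,6Z)-2-iodo-6-methyl-8-oxoocta-2,6-dienoate | COC(=O)/C(I)=C/CC/C(C)=C\C=O | intermediate
10 | (R)-2,2-dimethyl-1,3-dioxolane-4-carbaldehyde | CC1(C)OC[C@H](C=O)O1 | starting material
11 | methyl acrylate | C=CC(=O)OC | starting material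
12 | methyl 2-{[(4R)-2,2-dimethyl-1,3-dioxolan-4-yl](hydroxy)methyl}prop-2-enoate, both carbinol epimers | CC1(C)OC[C@H](C(O)C(=C)C(=O)OC)O1 | intermediate
13 | methyl (2Z)-2-(bromomethyl)-3-[(4S)-2,2-dimethyl-1,3-dioxolan-4-yl]prop-2-enoate | CC1(C)OC[C@H](/C=C(\CBr)C(=O)OC)O1 | intermediate
14 | allylchromium dichloride from 13 (CH2–CrCl2 in place of CH2–Br; equilibrating, reactive E form shown) | CC1(C)OC[C@H](/C=C(/C[Cr](Cl)Cl)C(=O)OC)O1 | intermediate
15 | seco hydroxy ester (6R,7S,8S), present as its chromium alkoxide: methyl (2Z,6Z,8R,9S)-9-[(4S)-2,2-dimethyl-1,3-dioxolan-4-yl]-8-hydroxy-2-iodo-10-(methoxycarbonyl)-6-methylundeca-2,6,10-trienoate | C=C(C(=O)OC)[C@@H]([C@H](O)/C=C(/C)CC/C=C(\I)C(=O)OC)[C@H]1COC(C)(C)O1 | intermediate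
16 | trans-lactone acetonide (6R,7S,8S): methyl (2Z,6Z)-7-{(2R,3S)-3-[(4S)-2,2-dimethyl-1,3-dioxolan-4-yl]-4-methylidene-5-oxooxolan-2-yl}-2-iodo-6-methylhepta-2,6-dienoate | C=C1C(=O)O[C@H](/C=C(/C)CC/C=C(\I)C(=O)OC)[C@H]1[C@H]2COC(C)(C)O2 | intermediate
17 | trans-lactone 8,9-diol (6R,7R,8S): as 16 with a (1S)-1,2-dihydroxyethyl group on C7 | C=C1C(=O)O[C@H](/C=C(/C)CC/C=C(\I)C(=O)OC)[C@H]1[C@H](O)CO | intermediate
18 | 8,9-bis(triethylsilyl) ether of 17 (6R,7S,8S) | C=C1C(=O)O[C@H](/C=C(/C)CC/C=C(\I)C(=O)OC)[C@H]1[C@H](O[Si](CC)(CC)CC)CO[Si](CC)(CC)CC | intermediate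
19 | C9 aldehyde (6R,7S,8S): trans-lactone with the Z iodoenoate chain on C6 and a (1S)-2-oxo-1-(triethylsilyloxy)ethyl group on C7 | C=C1C(=O)O[C@H](/C=C(/C)CC/C=C(\I)C(=O)OC)[C@H]1[C@H](O[Si](CC)(CC)CC)C=O | intermediate
20 | alkenylchromium dichloride from 19 (C10–CrCl2 in place of C10–I, geometry retained) | C=C1C(=O)O[C@H](/C=C(/C)CC/C=C(\[Cr](Cl)Cl)C(=O)OC)[C@H]1[C@H](O[Si](CC)(CC)CC)C=O | intermediate
21 | methyl (1(10)E,4Z,6R,7S,8S,9S)-9-hydroxy-8-(triethylsilyloxy)germacra-1(10),4,11(13)-trien-12,6-olid-14-oate | C=C1C(=O)O[C@@H]2/C=C(/C)CC/C=C(/C(=O)OC)[C@H](O)[C@@H](O[Si](CC)(CC)CC)[C@@H]12 | intermediate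
22 | methyl (1(10)E,4Z,6R,7S,8S,9S)-9-acetoxy-8-(triethylsilyloxy)germacra-1(10),4,11(13)-trien-12,6-olid-14-oate | C=C1C(=O)O[C@@H]2/C=C(/C)CC/C=C(/C(=O)OC)[C@H](OC(C)=O)[C@@H](O[Si](CC)(CC)CC)[C@@H]12 | intermediate
23 | methyl (1(10)E,4Z,6R,7R,8S,9S)-9-acetoxy-8-hydroxygermacra-1(10),4,11(13)-trien-12,6-olid-14-oate | C=C1C(=O)O[C@@H]2/C=C(/C)CC/C=C(/C(=O)OC)[C@H](OC(C)=O)[C@@H](O)[C@@H]12 | intermediate
24 | (R)-3-bromo-2-hydroxy-2-methylpropanoic acid | OC(=O)[C@@](C)(O)CBr | starting material
25 | (S)-2-methyloxirane-2-carboxylic acid (sodium salt in the flask) | OC(=O)[C@]1(C)CO1 | intermediate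
26 | (S)-2,3-dihydroxy-2-methylpropanoic acid | OC(=O)[C@@](C)(O)CO | intermediate
27 | methyl (S)-2,3-dihydroxy-2-methylpropanoate | COC(=O)[C@@](C)(O)CO | intermediate
28 | methyl (S)-2,2,4-trimethyl-1,3-dioxolane-4-carboxylate | COC(=O)[C@@]1(C)OC(C)(C)OC1 | intermediate
29 | (S)-2,2,4-trimethyl-1,3-dioxolane-4-carboxylic acid | OC(=O)[C@@]1(C)OC(C)(C)OC1 | intermediate
30 | mixed anhydride of 29 with 2,4,6-trichlorobenzoic acid | O=C(OC(=O)c1c(Cl)cc(Cl)cc1Cl)[C@@]1(C)OC(C)(C)OC1 | intermediate
31 | methyl (1(10)E,4Z,6R,7S,8S,9S)-9-acetoxy-8-{[(4S)-2,2,4-trimethyl-1,3-dioxolane-4-carbonyl]oxy}germacra-1(10),4,11(13)-trien-12,6-olid-14-oate | C=C1C(=O)O[C@@H]2/C=C(/C)CC/C=C(/C(=O)OC)[C@H](OC(C)=O)[C@@H](OC(=O)[C@@]3(C)OC(C)(C)OC3)[C@@H]12 | intermediate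
32 | CNP0197537.1, methyl (1(10)E,4Z,6R,7S,8S,9S)-9-acetoxy-8-{[(2S)-2,3-dihydroxy-2-methylpropanoyl]oxy}germacra-1(10),4,11(13)-trien-12,6-olid-14-oate | C=C1C(=O)O[C@@H]2/C=C(/C)CC/C=C(/C(=O)OC)[C@H](OC(C)=O)[C@@H](OC(=O)[C@@](C)(O)CO)[C@@H]12 | target

**Step count**

Total: 19 steps. Longest linear sequence: 14 steps (steps 1–5, 8–14, 18 and 19); steps 6–7 and 15–17 are side branches.

**Steps most likely to fail**

Step 12. The alkenylchromium may add to the other face of the C9 aldehyde, because the open-chain Felkin–Anh preference of an α-silyloxy aldehyde is for the 8,9-anti carbinol and only the geometry of the closing ring opposes it. Slow closure would also let protodemetalation compete. The fallback sets out from 19 and comes back at 21. The closure is run as in step 12 (through 20), and the 9-epimeric alcohol F1, alone or mixed with 21, is oxidised with Dess–Martin periodinane (NaHCO3, CH2Cl2, 0 °C) to the C9 ketone F2. Luche reduction (NaBH4, CeCl3, MeOH, −78 °C) then sets C9 by hydride delivery instead of C–C bond formation. With hydride as the incoming group, Felkin–Anh control by the α-silyloxy centre leads to the required syn 8,9-diol relationship and should give 21.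

Step 8. Single-electron reduction of the C10–I bond of 9 by divalent chromium may compete with reduction of the allylic bromide, which would remove the iodine needed for step 12. The fallback sets out from 4 and comes back at 17, and it introduces the iodoalkene only after the chromium step. Aldehyde 4 is protected as the dimethyl acetal F3 (HC(OMe)3, PPTS, MeOH). Methanolysis of the acetate (K2CO3, MeOH) gives the allylic alcohol F4, and MnO2 oxidation gives the Z enal F5. Chromium allylation with 13 under the conditions of step 8 proceeds through allylchromium 14 and the seco hydroxy ester F6 to the lactone F7. Aqueous acetic acid removes the acetonide and the dimethyl acetal together to give the diol aldehyde F8. The iodo-Wittig reaction of step 3 (iodo ylide 6 from 5 and NIS) on F8 then gives diol 17.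

Step 18. The acetyl group may migrate from O9 to the free O8 (or the lactone may shift onto O8) under the basic acylation conditions, while acylation of the hindered ring hydroxyl by a hindered acid is slow. The fallback sets out from 17 and comes back at 31, and it attaches the side chain before the ring is closed and before any acetate is present. The primary hydroxyl of 17 is silylated selectively (TESCl, imidazole, CH2Cl2, −20 °C) to give the 9-O-triethylsilyl ether F9. Its open-chain C8 hydroxyl is esterified with acid 29 through mixed anhydride 30 (conditions of step 18) to give the ester F10. The Swern protocol of step 11 converts the primary silyl ether into the C9 aldehyde F11. Ring closure under the conditions of step 12 proceeds through the alkenylchromium F12 to the C9 alcohol F13. Acetylation (Ac2O, DMAP, pyridine) gives 31.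

**Further compounds**

F1 | step 12 | methyl (1(10)E,4Z,6R,7S,8S,9R)-9-hydroxy-8-(triethylsilyloxy)germacra-1(10),4,11(13)-trien-12,6-olid-14-oate (9-epimer of 21) | C=C1C(=O)O[C@@H]2/C=C(/C)CC/C=C(/C(=O)OC)[C@@H](O)[C@@H](O[Si](CC)(CC)CC)[C@@H]12
F2 | step 12 | methyl (1(10)E,4Z,6R,7S,8S)-9-oxo-8-(triethylsilyloxy)germacra-1(10),4,11(13)-trien-12,6-olid-14-oate | C=C1C(=O)O[C@@H]2/C=C(/C)CC/C=C(/C(=O)OC)C(=O)[C@@H](O[Si](CC)(CC)CC)[C@@H]12
F3 | step 8 | (2Z)-6,6-dimethoxy-3-methylhex-2-en-1-yl acetate | COC(OC)CC/C(C)=C\COC(C)=O
F4 | step 8 | (2Z)-6,6-dimethoxy-3-methylhex-2-en-1-ol | COC(OC)CC/C(C)=C\CO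
F5 | step 8 | (2Z)-6,6-dimethoxy-3-methylhex-2-enal | COC(OC)CC/C(C)=C\C=O
F6 | step 8 | seco hydroxy ester with dimethyl acetal terminus (6R,7S,8S), as its chromium alkoxide | C=C(C(=O)OC)[C@@H]([C@H](O)/C=C(/C)CCC(OC)OC)[C@H]1COC(C)(C)O1
F7 | step 8 | trans-lactone acetonide with dimethyl acetal terminus (6R,7S,8S) | C=C1C(=O)O[C@H](/C=C(/C)CCC(OC)OC)[C@H]1[C@H]2COC(C)(C)O2
F8 | step 8 | trans-lactone 8,9-diol with C1 aldehyde terminus (6R,7R,8S) | C=C1C(=O)O[C@H](/C=C(/C)CCC=O)[C@H]1[C@H](O)CO
F9 | step 18 | 9-O-triethylsilyl ether of diol 17 (6R,7R,8S) | C=C1C(=O)O[C@H](/C=C(/C)CC/C=C(\I)C(=O)OC)[C@H]1[C@H](O)CO[Si](CC)(CC)CC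
F10 | step 18 | C8 ester of F9 with acid 29 (6R,7S,8S; side chain 4S) | C=C1C(=O)O[C@H](/C=C(/C)CC/C=C(\I)C(=O)OC)[C@H]1[C@H](OC(=O)[C@@]2(C)OC(C)(C)OC2)CO[Si](CC)(CC)CC
F11 | step 18 | C9 aldehyde carrying the C8 side-chain ester (6R,7S,8S) | C=C1C(=O)O[C@H](/C=C(/C)CC/C=C(\I)C(=O)OC)[C@H]1[C@H](OC(=O)[C@@]2(C)OC(C)(C)OC2)C=O
F12 | step 18 | alkenylchromium dichloride from F11 | C=C1C(=O)O[C@H](/C=C(/C)CC/C=C(\[Cr](Cl)Cl)C(=O)OC)[C@H]1[C@H](OC(=O)[C@@]2(C)OC(C)(C)OC2)C=O
F13 | step 18 | methyl (1(10)E,4Z,6R,7S,8S,9S)-9-hydroxy-8-{[(4S)-2,2,4-trimethyl-1,3-dioxolane-4-carbonyl]oxy}germacra-1(10),4,11(13)-trien-12,6-olid-14-oate | C=C1C(=O)O[C@@H]2/C=C(/C)CC/C=C(/C(=O)OC)[C@H](O)[C@@H](OC(=O)[C@@]3(C)OC(C)(C)OC3)[C@@H]12
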